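The new flask cannot be read off the autumn curve: the autumn run held 2 M of incoming ligand, the flask holds 3.00 M, and no earlier run changes that charge, so what follows is a reasoned guess.

| flask | starting complex | incoming ligand | remark | time |
|---|---|---|---|---|
| autumn | 1 M | 2 M | run made earlier |  |
| flask | 1.0 M | 3.00 M |  | 3.0 h |

autumn run (percent of the starting complex charged)

| time / h | complex with one exchanged / % | complex with two exchanged / % |
|---|---|---|
| 0.250 | 22.6 | 8.2 |
| 0.500 | 23.9 | 14.4 |
| 1.00 | 21.0 | 19.3 |
| 2.00 | 15.2 | 23.7 |
| 4.00 | 8.0 | 27.6 |

(scatter of a reading: 1 percentage point)

- in percentages every species weighs as the starting complex in it: one self-condensation product counts as two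
- candidate steps: leaving ligand -> by-product carried off; starting complex + incoming ligand <-> leaving ligand + complex with one exchanged; 2 starting complex -> self-condensation product; complex with two exchanged <-> isomer of the product; complex with one exchanged + incoming ligand <-> leaving ligand + complex with two exchanged
- no earlier run changes the charge of incoming ligand; that part of a forecast is a guess

* equivalents of incoming ligand to starting complex, everything else as given, that leave most complex with one exchanged at 3.0 h
* the amount of complex with one exchanged then, in percent of the starting complex charged
* the amount of complex with one exchanged with the amounts as given

Take the autumn table at its late end first. Complex with one exchanged falls from 15.2% to 8.0% between 2.00 h and 4.00 h, a read half-life of 2.16 h. Assuming that the rate of this fall is proportional to the ligand charge, the quantity to carry is the halving dose, the charge of incoming ligand times the late half-life, 4.32 M·h.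

Now the early end. The two complexes together reach 40.3% at 1.00 h, more than in any other row. Counting the rest of the autumn charge roughly as self-condensation gives a selectivity factor, the two complexes over that rest and divided by the ligand charge, of 0.338 M⁻¹, assumed the same at another charge.

Joining the ends, the flask's charge times time runs 0.231 halvings past the last autumn reading, and its share of the two complexes is reckoned at 1.25 times the autumn one, so this reckoning gives 8.51%. In this reckoning more ligand raises that share but brings the halvings sooner, and the two balance at 1.41 M, that is 1.41 equivalents, with 11.7%.

The forecast differs, with 13.5% as charged and 18% at 5 equiv, and says of its numbers “This is an extrapolation”.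

The flask gives 8.34% as charged and 11.3% at 1.12 equiv.

    leaving ligand → by-product carried off (k = 0.0280 min⁻¹)
    starting complex + incoming ligand ⇌ leaving ligand + complex with one exchanged (K = 0.410, k = 0.0250 M⁻¹ min⁻¹)
    2 starting complex → self-condensation product (k = 0.0370 M⁻¹ min⁻¹)
    complex with two exchanged ⇌ isomer of the product (K = 1.10, k = 0.00420 min⁻¹)
    complex with one exchanged + incoming ligand ⇌ leaving ligand + complex with two exchanged (K = 0.180, k = 0.0270 M⁻¹ min⁻¹)

At 3.00 h in the flask starting complex, the limiting reagent, is down to 1.1% of its charge, less than the 63% of incoming ligand left. The halving dose gives complex with one exchanged in this flask a half-life of 1.44 h; its fall from 17.8% at 1.50 h to 8.34% at 3.00 h shows 1.37 h.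

Read the same flask at 5.0 h: the halving dose takes the 8.34% of complex with one exchanged down over the further 2.00 h to 3.19%. The computed flask holds 2.47%.

The numbers in the tables are calculated from invented constants; scatter was added.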